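**Strategy.** Each half of the target is a cyclohexane (ring A) trans-fused to a 2-benzoxepin-1-one, and the two halves are mirror images joined through an ester. The plan cuts the ring A fusion bond C5a–C9a: C9a is α to the lactone carbonyl C1 and C5a is α to the vinylic carbon C5, a masked aldehyde, so both are nucleophilic carbons that must be joined oxidatively. Anodic cyclisation of an acyclic β-keto ester bearing a methyl enol ether, made by cleaving hydrogenated limonene, closes ring A in one operation, sets both fusion centres relative to the isopropyl centre C6 and releases C5 as its dimethyl acetal. Both limonene enantiomers are processed identically, then united.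

Key step: step 5

**Remarks on the chemistry (assumptions)**
- Numbering: each half is a 1-oxo-1,3,5a,6,7,8,9,9a-octahydro-2-benzoxepine. C1 is the lactone carbonyl, C4 bears the carboxyl, C5 is the vinylic CH, C5a and C9a are the fusion carbons, C6 bears isopropyl, C9 is the carbinol; ring A is C5a–C6–C7–C8–C9–C9a.
- From the target SMILES, the diol half is (5aS,6R,9S,9aS) and the half with the free acid is (5aR,6S,9R,9aR), its mirror image. The first maps onto (S)-limonene (steps 1–13), the second onto (R)-limonene (steps 14–24).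
- The enol ethers 8 and 28 are expected as E/Z mixtures (E drawn); both isomers converge in the cyclisation.
- The benzoxepinone is an allylic carboxylate of the Baylis–Hillman type. After ring closure no zerovalent palladium, soft nucleophile or strongly nucleophilic amine is used. For that reason the acid is carried as a 2-(trimethylsilyl)ethyl ester and the last diol is made in the final step.
- Compounds 11, 12 and 14 are taken as purchasable.

**Route**

Step 1
Reactants: 1 (S)-limonene
Product: 2 (4S)-1-methyl-4-(propan-2-yl)cyclohex-1-ene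
Conditions: H2 (1 atm), RhCl(PPh3)3 (1 mol %), toluene/EtOH, rt
Reagents that add atoms: none
Why: Homogeneous hydrogenation with RhCl(PPh3)3 saturates the unhindered 1,1-disubstituted isopropenyl alkene much faster than the trisubstituted ring alkene and does not touch the stereocentre.

Step 2
Reactants: 2 (4S)-1-methyl-4-(propan-2-yl)cyclohex-1-ene
Product: 4 (5S)-7,7-dimethoxy-5-(propan-2-yl)heptan-2-one, via keto aldehyde 3 (not isolated)
Conditions: O3, CH2Cl2/MeOH, −78 °C; Me2S, −78 °C → rt; then TsOH·H2O (cat.), rt; NaHCO3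
Reagents that add atoms: ozone, [O-][O+]=O; methanol, CO
Why: Ozonolysis with reductive work-up cleaves the ring alkene to methyl ketone and aldehyde, and acid-catalysed acetalisation in methanol takes the aldehyde only because the methyl ketone forms its ketal far less readily.

Step 3
Reactants: 4 (5S)-7,7-dimethoxy-5-(propan-2-yl)heptan-2-one; 5 dimethyl carbonate
Product: 6 methyl (6S)-8,8-dimethoxy-3-oxo-6-(propan-2-yl)octanoate
Conditions: NaH (2.5 equiv), MeOH (cat.), THF, reflux; then AcOH, 0 °C
Reagents that add atoms: none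
Why: Claisen-type C-acylation of the ketone enolate is reversible and funnels to the methyl terminus, where the less substituted β-keto ester is held as its sodium enolate; the acetal is inert to base.

Step 4
Reactants: 6 methyl (6S)-8,8-dimethoxy-3-oxo-6-(propan-2-yl)octanoate
Product: 8 methyl (6R,7E)-8-methoxy-3-oxo-6-(propan-2-yl)oct-7-enoate, via O-trimethylsilyl enol ether 7 (not isolated)
Conditions: TMSOTf (2.4 equiv), i-Pr2NEt (3 equiv), CH2Cl2, −20 °C → rt; then K2CO3 (cat.), MeOH, 0 °C; aq. NaHCO3
Reagents that add atoms: trimethylsilyl trifluoromethanesulfonate, C[Si](C)(C)OS(=O)(=O)C(F)(F)F (silyl group of intermediate 7 only)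
Why: Gassman elimination, in which the silyl triflate ionises the acetal to an oxocarbenium ion that the hindered amine deprotonates to the methyl enol ether while the β-keto ester is parked as its O-silyl enol ether and returned by mild methanolysis; the descriptor at C6 changes by priority only.

Step 5
Reactants: 8 methyl (6R,7E)-8-methoxy-3-oxo-6-(propan-2-yl)oct-7-enoate
Product: 9 methyl (1S,2R,3R)-2-(dimethoxymethyl)-6-oxo-3-(propan-2-yl)cyclohexane-1-carboxylate
Conditions: reticulated vitreous carbon anode, carbon rod cathode, undivided cell, constant current (about 8 mA), 0.1 M LiClO4 in MeOH/THF (1:1), 2,6-lutidine (4 equiv), rt, 2.0–2.2 F/mol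
Reagents that add atoms: methanol, CO
Why: Anodic oxidation of the lutidine-buffered β-keto ester enol(ate) (or of the enol ether, both radical ions collapsing to the same bond) makes C2 an electrophilic radical that adds to the oxygen-free carbon C7 of the enol ether; the α-methoxy radical gives up a second electron and methanol traps the oxocarbenium ion as the dimethyl acetal, while protons are reduced to H2 at the cathode. The closest known reaction type is the anodic or Mn(OAc)3-type oxidative cyclisation of 1,3-dicarbonyl compounds onto electron-rich alkenes (anodic olefin coupling). Ring A closes in the 6-exo-trig mode through the new C2–C7 bond, the later C9a–C5a fusion bond. The carbon that becomes C5a is set trans to isopropyl by a chair-like transition state with the isopropyl group and the methoxyvinyl terminus both equatorial, the limonene stereocentre being the controlling element; the carbon between the carbonyls (later C9a) is epimerisable and settles with the ester equatorial, giving the all-trans product. The step needs attack at the β-carbon of the enol ether (six- and not seven-membered ring), secured by the polarisation of the enol ether and the stability of the α-oxy radical, and it must stop before the product is oxidised again, which the charge limit and the hindered tertiary C–H of the product serve. Methyl ester, methyl enol ether and methanol are matched so that no ester exchange occurs and the acetal carries no extra stereocentre.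

Step 6
Reactants: 9 methyl (1S,2R,3R)-2-(dimethoxymethyl)-6-oxo-3-(propan-2-yl)cyclohexane-1-carboxylate
Product: 10 methyl (1S,2R,3R)-2-formyl-6-oxo-3-(propan-2-yl)cyclohexane-1-carboxylate
Conditions: 1 M HCl (aq), THF, rt
Reagents that add atoms: water, O
Why: Acid-catalysed acetal hydrolysis; the formyl-bearing carbon is epimerisable but already holds the thermodynamically preferred all-equatorial arrangement.

Step 7
Reactants: 11 (diethoxyphosphoryl)acetic acid; 12 2-(trimethylsilyl)ethanol
Product: 13 2-(trimethylsilyl)ethyl (diethoxyphosphoryl)acetate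
Conditions: EDC·HCl, DMAP (cat.), CH2Cl2, 0 °C → rt
Reagents that add atoms: none
Why: Steglich-type carbodiimide esterification of an unhindered acid with a primary alcohol.

Step 8
Reactants: 13 2-(trimethylsilyl)ethyl (diethoxyphosphoryl)acetate; 14 (chloromethoxy)tri(propan-2-yl)silane
Product: 15 2-(trimethylsilyl)ethyl 2-(diethoxyphosphoryl)-3-{[tri(propan-2-yl)silyl]oxy}propanoate (racemic)
Conditions: NaH (1.0 equiv), THF, 0 °C; then 14, 0 °C → rt
Reagents that add atoms: none
Why: C-alkylation of the stabilised phosphonoacetate anion by an α-chloro ether, as with chloromethyl ethers and malonates; a slight excess of 13 suppresses double alkylation.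

Step 9
Reactants: 10 methyl (1S,2R,3R)-2-formyl-6-oxo-3-(propan-2-yl)cyclohexane-1-carboxylate; 15 2-(trimethylsilyl)ethyl 2-(diethoxyphosphoryl)-3-{[tri(propan-2-yl)silyl]oxy}propanoate
Product: 16 methyl (1S,2S,3R)-6-oxo-3-(propan-2-yl)-2-[(1E)-3-{[tri(propan-2-yl)silyl]oxy}-2-{[2-(trimethylsilyl)ethoxy]carbonyl}prop-1-en-1-yl]cyclohexane-1-carboxylate
Conditions: 15 (1.5 equiv), LiCl, DBU (2.6 equiv), MeCN, 0 °C → rt
Reagents that add atoms: none
Why: Horner–Wadsworth–Emmons olefination under Masamune–Roush conditions, in which the β-keto ester sits as its unreactive enolate so that only the aldehyde reacts, and the equilibrating adducts collapse to the E alkene with the ring carbon trans to the ester and cis to the silyloxymethyl arm needed for ring closure.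

Step 10
Reactants: 16 (silyl ether from step 9)
Product: 17 methyl (1S,2S,3R)-2-[(1E)-3-hydroxy-2-{[2-(trimethylsilyl)ethoxy]carbonyl}prop-1-en-1-yl]-6-oxo-3-(propan-2-yl)cyclohexane-1-carboxylate
Conditions: HF·pyridine, pyridine, THF, 0 °C → rt
Reagents that add atoms: none
Why: Cleavage of the primary triisopropylsilyl ether by buffered HF, which leaves the 2-(trimethylsilyl)ethyl ester and the β-keto ester alone.

Step 11
Reactants: 17 (allylic alcohol from step 10)
Product: 19 2-(trimethylsilyl)ethyl (5aS,6R,9aS)-1,9-dioxo-6-(propan-2-yl)-1,3,5a,6,7,8,9,9a-octahydro-2-benzoxepine-4-carboxylate, via α-oxoketene 18 (not isolated)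
Conditions: xylenes (0.005 M), 140 °C, 4 Å molecular sieves (Soxhlet)
Reagents that add atoms: none
Why: Thermal β-keto ester exchange, in which only the enolisable β-keto ester can expel methanol to an α-oxoketene that the cis-disposed allylic hydroxyl captures to close the seven-membered lactone, the acrylate ester having no such pathway; C9a then settles in the trans-fused, equatorial arrangement.

Step 12
Reactants: 19 (β-keto lactone from step 11)
Product: 20 2-(trimethylsilyl)ethyl (5aS,6R,9aS)-9-methylidene-1-oxo-6-(propan-2-yl)-1,3,5a,6,7,8,9,9a-octahydro-2-benzoxepine-4-carboxylate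
Conditions: Zn, CH2Br2, TiCl4 (pre-formed Lombardo reagent), THF/CH2Cl2, 0 °C → rt
Reagents that add atoms: dibromomethane, BrCBr
Why: Takai–Lombardo methylenation with the non-basic zinc–titanium carbenoid, the reagent of choice for enolisable, base-sensitive ketones, which leaves lactone and ester carbonyls untouched so that C9a keeps its configuration.

Step 13
Reactants: 20 (methylidene lactone from step 12)
Product: 21 (5aS,6R,9aS)-9-methylidene-1-oxo-6-(propan-2-yl)-1,3,5a,6,7,8,9,9a-octahydro-2-benzoxepine-4-carboxylic acid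
Conditions: TASF (tris(dimethylamino)sulfonium difluorotrimethylsilicate), DMF, 0 °C; aq. HCl work-up
Reagents that add atoms: none
Why: Fluoride attack at silicon fragments the 2-(trimethylsilyl)ethyl ester to ethene and the carboxylate under nearly neutral conditions that spare the exocyclic alkene and the allylic lactone.

Step 14
Reactants: 22 (R)-limonene
Product: 23 (4R)-1-methyl-4-(propan-2-yl)cyclohex-1-ene
Conditions: H2 (1 atm), RhCl(PPh3)3 (1 mol %), toluene/EtOH, rt
Reagents that add atoms: none
Why: Selective homogeneous hydrogenation of the isopropenyl group as in step 1, on the enantiomer.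

Step 15
Reactants: 23 (4R)-1-methyl-4-(propan-2-yl)cyclohex-1-ene
Product: 25 (5R)-7,7-dimethoxy-5-(propan-2-yl)heptan-2-one, via keto aldehyde 24 (not isolated)
Conditions: O3, CH2Cl2/MeOH, −78 °C; Me2S, −78 °C → rt; then TsOH·H2O (cat.), rt; NaHCO3
Reagents that add atoms: ozone, [O-][O+]=O; methanol, CO
Why: Ozonolysis and aldehyde-selective acetalisation as in step 2.

Step 16
Reactants: 25 (5R)-7,7-dimethoxy-5-(propan-2-yl)heptan-2-one; 5 dimethyl carbonate
Product: 26 methyl (6R)-8,8-dimethoxy-3-oxo-6-(propan-2-yl)octanoate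
Conditions: NaH (2.5 equiv), MeOH (cat.), THF, reflux; then AcOH, 0 °C
Reagents that add atoms: none
Why: Regioselective Claisen-type carbomethoxylation of the methyl ketone as in step 3.

Step 17
Reactants: 26 methyl (6R)-8,8-dimethoxy-3-oxo-6-(propan-2-yl)octanoate
Product: 28 methyl (6S,7E)-8-methoxy-3-oxo-6-(propan-2-yl)oct-7-enoate, via O-trimethylsilyl enol ether 27 (not isolated)
Conditions: TMSOTf (2.4 equiv), i-Pr2NEt (3 equiv), CH2Cl2, −20 °C → rt; then K2CO3 (cat.), MeOH, 0 °C; aq. NaHCO3
Reagents that add atoms: trimethylsilyl trifluoromethanesulfonate, C[Si](C)(C)OS(=O)(=O)C(F)(F)F (silyl group of intermediate 27 only)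
Why: Gassman acetal-to-enol-ether elimination as in step 4.

Step 18
Reactants: 28 methyl (6S,7E)-8-methoxy-3-oxo-6-(propan-2-yl)oct-7-enoate
Product: 29 methyl (1R,2S,3S)-2-(dimethoxymethyl)-6-oxo-3-(propan-2-yl)cyclohexane-1-carboxylate
Conditions: reticulated vitreous carbon anode, carbon rod cathode, undivided cell, constant current (about 8 mA), 0.1 M LiClO4 in MeOH/THF (1:1), 2,6-lutidine (4 equiv), rt, 2.0–2.2 F/mol
Reagents that add atoms: methanol, CO
Why: Anodic oxidative 6-exo cyclisation as in step 5, where the mirror-image precursor passes through the mirror-image chair-like transition state and the carbon between the carbonyls again settles equatorial, giving the all-trans enantiomer.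

Step 19
Reactants: 29 (acetal from step 18)
Product: 30 methyl (1R,2S,3S)-2-formyl-6-oxo-3-(propan-2-yl)cyclohexane-1-carboxylate
Conditions: 1 M HCl (aq), THF, rt
Reagents that add atoms: water, O
Why: Acid-catalysed acetal hydrolysis as in step 6.

Step 20
Reactants: 30 (aldehyde from step 19); 15 2-(trimethylsilyl)ethyl 2-(diethoxyphosphoryl)-3-{[tri(propan-2-yl)silyl]oxy}propanoate
Product: 31 methyl (1R,2R,3S)-6-oxo-3-(propan-2-yl)-2-[(1E)-3-{[tri(propan-2-yl)silyl]oxy}-2-{[2-(trimethylsilyl)ethoxy]carbonyl}prop-1-en-1-yl]cyclohexane-1-carboxylate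
Conditions: 15 (1.5 equiv), LiCl, DBU (2.6 equiv), MeCN, 0 °C → rt
Reagents that add atoms: none
Why: E-selective Horner–Wadsworth–Emmons olefination as in step 9.

Step 21
Reactants: 31 (silyl ether from step 20)
Product: 32 methyl (1R,2R,3S)-2-[(1E)-3-hydroxy-2-{[2-(trimethylsilyl)ethoxy]carbonyl}prop-1-en-1-yl]-6-oxo-3-(propan-2-yl)cyclohexane-1-carboxylate
Conditions: HF·pyridine, pyridine, THF, 0 °C → rt
Reagents that add atoms: none
Why: Selective cleavage of the primary triisopropylsilyl ether as in step 10.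

Step 22
Reactants: 32 (allylic alcohol from step 21)
Product: 34 2-(trimethylsilyl)ethyl (5aR,6S,9aR)-1,9-dioxo-6-(propan-2-yl)-1,3,5a,6,7,8,9,9a-octahydro-2-benzoxepine-4-carboxylate, via α-oxoketene 33 (not isolated)
Conditions: xylenes (0.005 M), 140 °C, 4 Å molecular sieves (Soxhlet)
Reagents that add atoms: none
Why: Thermal β-keto ester exchange through the α-oxoketene with lactonisation as in step 11.

Step 23
Reactants: 34 (β-keto lactone from step 22)
Product: 35 2-(trimethylsilyl)ethyl (5aR,6S,9aR)-9-methylidene-1-oxo-6-(propan-2-yl)-1,3,5a,6,7,8,9,9a-octahydro-2-benzoxepine-4-carboxylate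
Conditions: Zn, CH2Br2, TiCl4 (pre-formed Lombardo reagent), THF/CH2Cl2, 0 °C → rt
Reagents that add atoms: dibromomethane, BrCBr
Why: Takai–Lombardo methylenation as in step 12.

Step 24
Reactants: 35 (methylidene lactone from step 23)
Product: 36 2-(trimethylsilyl)ethyl (5aR,6S,9R,9aR)-9-hydroxy-9-(hydroxymethyl)-1-oxo-6-(propan-2-yl)-1,3,5a,6,7,8,9,9a-octahydro-2-benzoxepine-4-carboxylate
Conditions: OsO4 (2 mol %), NMO, acetone/H2O, 0 °C → rt
Reagents that add atoms: N-methylmorpholine N-oxide, C[N+]1([O-])CCOCC1; water, O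
Why: Upjohn dihydroxylation takes the electron-rich exocyclic alkene in preference to the electron-poor enoate, and the bulky osmium reagent should add to the equatorial face of the methylenecyclohexane chair (all three ring substituents equatorial, axial face shielded by the syn-axial hydrogens and C1), which places the tertiary hydroxyl equatorial and the hydroxymethyl group axial, cis to C1 (9R).

Step 25
Reactants: 21 (5aS,6R,9aS)-9-methylidene-1-oxo-6-(propan-2-yl)-1,3,5a,6,7,8,9,9a-octahydro-2-benzoxepine-4-carboxylic acid; 36 (diol from step 24)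
Product: 37 [(5aR,6S,9R,9aR)-9-hydroxy-1-oxo-6-(propan-2-yl)-4-{[2-(trimethylsilyl)ethoxy]carbonyl}-1,3,5a,6,7,8,9,9a-octahydro-2-benzoxepin-9-yl]methyl (5aS,6R,9aS)-9-methylidene-1-oxo-6-(propan-2-yl)-1,3,5a,6,7,8,9,9a-octahydro-2-benzoxepine-4-carboxylate
Conditions: EDC·HCl, DMAP (0.1 equiv), CH2Cl2, 0 °C → rt
Reagents that add atoms: none
Why: Carbodiimide (Steglich) esterification acylates only the primary hydroxyl of 36, the tertiary hydroxyl being inert, and low temperature with catalytic DMAP keeps the hydroxy lactone from acyl shifts.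

Step 26
Reactants: 37 (dimeric ester from step 25)
Product: 38 (5aR,6S,9R,9aR)-9-hydroxy-9-({[(5aS,6R,9aS)-9-methylidene-1-oxo-6-(propan-2-yl)-1,3,5a,6,7,8,9,9a-octahydro-2-benzoxepine-4-carbonyl]oxy}methyl)-1-oxo-6-(propan-2-yl)-1,3,5a,6,7,8,9,9a-octahydro-2-benzoxepine-4-carboxylic acid
Conditions: TASF, DMF, 0 °C; aq. HCl work-up
Reagents that add atoms: none
Why: Fluoride-induced fragmentation of the 2-(trimethylsilyl)ethyl ester as in step 13, done while no free hydroxymethyl group sits next to a lactone carbonyl, so that translactonisation cannot be triggered.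

Step 27
Reactants: 38 (dimeric acid from step 26)
Product: 39 target, (5aR,6S,9R,9aR)-9-hydroxy-9-({[(5aS,6R,9S,9aS)-9-hydroxy-9-(hydroxymethyl)-1-oxo-6-(propan-2-yl)-1,3,5a,6,7,8,9,9a-octahydro-2-benzoxepine-4-carbonyl]oxy}methyl)-1-oxo-6-(propan-2-yl)-1,3,5a,6,7,8,9,9a-octahydro-2-benzoxepine-4-carboxylic acid
Conditions: OsO4 (5 mol %), NMO, acetone/H2O, 0 °C → rt; NaHSO3, work-up at pH 3
Reagents that add atoms: N-methylmorpholine N-oxide, C[N+]1([O-])CCOCC1; water, O
Why: Upjohn dihydroxylation as in step 24 on the only electron-rich alkene left, where equatorial-face attack on the (S)-limonene-derived half should give the equatorial tertiary hydroxyl and axial hydroxymethyl group (9S) under near-neutral conditions that suit the finished hydroxy lactone.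

**Compound list**

1 | (S)-limonene | CC(=C)[C@H]1CCC(C)=CC1 | starting material
2 | (4S)-1-methyl-4-(propan-2-yl)cyclohex-1-ene | CC(C)[C@H]1CCC(C)=CC1 | intermediate
3 | (3S)-6-oxo-3-(propan-2-yl)heptanal (not isolated) | CC(C)[C@H](CC=O)CCC(C)=O | intermediate
4 | (5S)-7,7-dimethoxy-5-(propan-2-yl)heptan-2-one | CC(C)[C@H](CC(OC)OC)CCC(C)=O | intermediate
5 | dimethyl carbonate | COC(=O)OC | starting material
6 | methyl (6S)-8,8-dimethoxy-3-oxo-6-(propan-2-yl)octanoate | CC(C)[C@H](CC(OC)OC)CCC(=O)CC(=O)OC | intermediate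
7 | methyl (2Z,6R,7E)-8-methoxy-6-(propan-2-yl)-3-[(trimethylsilyl)oxy]octa-2,7-dienoate (not isolated) | CC(C)[C@H](/C=C/OC)CC/C(O[Si](C)(C)C)=C/C(=O)OC | intermediate
8 | methyl (6R,7E)-8-methoxy-3-oxo-6-(propan-2-yl)oct-7-enoate (E drawn, E/Z mixture usable) | CC(C)[C@H](/C=C/OC)CCC(=O)CC(=O)OC | intermediate
9 | methyl (1S,2R,3R)-2-(dimethoxymethyl)-6-oxo-3-(propan-2-yl)cyclohexane-1-carboxylate (all-trans) | CC(C)[C@H]1CCC(=O)[C@@H](C(=O)OC)[C@@H]1C(OC)OC | intermediate
10 | methyl (1S,2R,3R)-2-formyl-6-oxo-3-(propan-2-yl)cyclohexane-1-carboxylate | CC(C)[C@H]1CCC(=O)[C@@H](C(=O)OC)[C@@H]1C=O | intermediate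
11 | (diethoxyphosphoryl)acetic acid | OC(=O)CP(=O)(OCC)OCC | starting material
12 | 2-(trimethylsilyl)ethanol | C[Si](C)(C)CCO | starting material
13 | 2-(trimethylsilyl)ethyl (diethoxyphosphoryl)acetate | CCOP(=O)(CC(=O)OCC[Si](C)(C)C)OCC | intermediate
14 | (chloromethoxy)tri(propan-2-yl)silane | CC(C)[Si](OCCl)(C(C)C)C(C)C | starting material
15 | 2-(trimethylsilyl)ethyl 2-(diethoxyphosphoryl)-3-{[tri(propan-2-yl)silyl]oxy}propanoate (racemic) | CCOP(=O)(OCC)C(CO[Si](C(C)C)(C(C)C)C(C)C)C(=O)OCC[Si](C)(C)C | intermediate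
16 | methyl (1S,2S,3R)-6-oxo-3-(propan-2-yl)-2-[(1E)-3-{[tri(propan-2-yl)silyl]oxy}-2-{[2-(trimethylsilyl)ethoxy]carbonyl}prop-1-en-1-yl]cyclohexane-1-carboxylate | CC(C)[C@H]1CCC(=O)[C@@H](C(=O)OC)[C@@H]1/C=C(\CO[Si](C(C)C)(C(C)C)C(C)C)C(=O)OCC[Si](C)(C)C | intermediate
17 | methyl (1S,2S,3R)-2-[(1E)-3-hydroxy-2-{[2-(trimethylsilyl)ethoxy]carbonyl}prop-1-en-1-yl]-6-oxo-3-(propan-2-yl)cyclohexane-1-carboxylate | CC(C)[C@H]1CCC(=O)[C@@H](C(=O)OC)[C@@H]1/C=C(\CO)C(=O)OCC[Si](C)(C)C | intermediate
18 | α-oxoketene from 17 by loss of methanol, the ester-bearing ring carbon now C=C=O, other centres as in 17 (not isolated) | CC(C)[C@H]1CCC(=O)C(=C=O)[C@@H]1/C=C(\CO)C(=O)OCC[Si](C)(C)C | intermediate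
19 | 2-(trimethylsilyl)ethyl (5aS,6R,9aS)-1,9-dioxo-6-(propan-2-yl)-1,3,5a,6,7,8,9,9a-octahydro-2-benzoxepine-4-carboxylate | CC(C)[C@H]1CCC(=O)[C@H]2C(=O)OCC(C(=O)OCC[Si](C)(C)C)=C[C@H]12 | intermediate
20 | 2-(trimethylsilyl)ethyl (5aS,6R,9aS)-9-methylidene-1-oxo-6-(propan-2-yl)-1,3,5a,6,7,8,9,9a-octahydro-2-benzoxepine-4-carboxylate | CC(C)[C@H]1CCC(=C)[C@H]2C(=O)OCC(C(=O)OCC[Si](C)(C)C)=C[C@H]12 | intermediate
21 | (5aS,6R,9aS)-9-methylidene-1-oxo-6-(propan-2-yl)-1,3,5a,6,7,8,9,9a-octahydro-2-benzoxepine-4-carboxylic acid | CC(C)[C@H]1CCC(=C)[C@H]2C(=O)OCC(C(=O)O)=C[C@H]12 | intermediate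
22 | (R)-limonene | CC(=C)[C@@H]1CCC(C)=CC1 | starting material
23 | (4R)-1-methyl-4-(propan-2-yl)cyclohex-1-ene | CC(C)[C@@H]1CCC(C)=CC1 | intermediate
24 | (3R)-6-oxo-3-(propan-2-yl)heptanal (not isolated) | CC(C)[C@@H](CC=O)CCC(C)=O | intermediate
25 | (5R)-7,7-dimethoxy-5-(propan-2-yl)heptan-2-one | CC(C)[C@@H](CC(OC)OC)CCC(C)=O | intermediate
26 | methyl (6R)-8,8-dimethoxy-3-oxo-6-(propan-2-yl)octanoate | CC(C)[C@@H](CC(OC)OC)CCC(=O)CC(=O)OC | intermediate
27 | methyl (2Z,6S,7E)-8-methoxy-6-(propan-2-yl)-3-[(trimethylsilyl)oxy]octa-2,7-dienoate (not isolated) | CC(C)[C@@H](/C=C/OC)CC/C(O[Si](C)(C)C)=C/C(=O)OC | intermediate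
28 | methyl (6S,7E)-8-methoxy-3-oxo-6-(propan-2-yl)oct-7-enoate (E drawn, E/Z mixture usable) | CC(C)[C@@H](/C=C/OC)CCC(=O)CC(=O)OC | intermediate
29 | methyl (1R,2S,3S)-2-(dimethoxymethyl)-6-oxo-3-(propan-2-yl)cyclohexane-1-carboxylate (all-trans) | CC(C)[C@@H]1CCC(=O)[C@H](C(=O)OC)[C@H]1C(OC)OC | intermediate
30 | methyl (1R,2S,3S)-2-formyl-6-oxo-3-(propan-2-yl)cyclohexane-1-carboxylate | CC(C)[C@@H]1CCC(=O)[C@H](C(=O)OC)[C@H]1C=O | intermediate
31 | methyl (1R,2R,3S)-6-oxo-3-(propan-2-yl)-2-[(1E)-3-{[tri(propan-2-yl)silyl]oxy}-2-{[2-(trimethylsilyl)ethoxy]carbonyl}prop-1-en-1-yl]cyclohexane-1-carboxylate | CC(C)[C@@H]1CCC(=O)[C@H](C(=O)OC)[C@H]1/C=C(\CO[Si](C(C)C)(C(C)C)C(C)C)C(=O)OCC[Si](C)(C)C | intermediate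
32 | methyl (1R,2R,3S)-2-[(1E)-3-hydroxy-2-{[2-(trimethylsilyl)ethoxy]carbonyl}prop-1-en-1-yl]-6-oxo-3-(propan-2-yl)cyclohexane-1-carboxylate | CC(C)[C@@H]1CCC(=O)[C@H](C(=O)OC)[C@H]1/C=C(\CO)C(=O)OCC[Si](C)(C)C | intermediate
33 | α-oxoketene from 32 by loss of methanol, enantiomer of 18 (not isolated) | CC(C)[C@@H]1CCC(=O)C(=C=O)[C@H]1/C=C(\CO)C(=O)OCC[Si](C)(C)C | intermediate
34 | 2-(trimethylsilyl)ethyl (5aR,6S,9aR)-1,9-dioxo-6-(propan-2-yl)-1,3,5a,6,7,8,9,9a-octahydro-2-benzoxepine-4-carboxylate | CC(C)[C@@H]1CCC(=O)[C@@H]2C(=O)OCC(C(=O)OCC[Si](C)(C)C)=C[C@@H]12 | intermediate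
35 | 2-(trimethylsilyl)ethyl (5aR,6S,9aR)-9-methylidene-1-oxo-6-(propan-2-yl)-1,3,5a,6,7,8,9,9a-octahydro-2-benzoxepine-4-carboxylate | CC(C)[C@@H]1CCC(=C)[C@@H]2C(=O)OCC(C(=O)OCC[Si](C)(C)C)=C[C@@H]12 | intermediate
36 | 2-(trimethylsilyl)ethyl (5aR,6S,9R,9aR)-9-hydroxy-9-(hydroxymethyl)-1-oxo-6-(propan-2-yl)-1,3,5a,6,7,8,9,9a-octahydro-2-benzoxepine-4-carboxylate | CC(C)[C@@H]1CC[C@](O)(CO)[C@@H]2C(=O)OCC(C(=O)OCC[Si](C)(C)C)=C[C@@H]12 | intermediate
37 | ester of acid 21 with the primary hydroxyl of 36 (name in step 25) | CC(C)[C@H]1CCC(=C)[C@H]2C(=O)OCC(C(=O)OC[C@@]3(O)CC[C@@H](C(C)C)[C@@H]4C=C(C(=O)OCC[Si](C)(C)C)COC(=O)[C@H]43)=C[C@H]12 | intermediate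
38 | free carboxylic acid of 37 (name in step 26) | CC(C)[C@H]1CCC(=C)[C@H]2C(=O)OCC(C(=O)OC[C@@]3(O)CC[C@@H](C(C)C)[C@@H]4C=C(C(=O)O)COC(=O)[C@H]43)=C[C@H]12 | intermediate
39 | CNP0340505.1 (name in step 27) | CC(C)[C@H]1CC[C@@](O)(CO)[C@H]2C(=O)OCC(C(=O)OC[C@@]3(O)CC[C@@H](C(C)C)[C@@H]4C=C(C(=O)O)COC(=O)[C@H]43)=C[C@H]12 | target

**Count and risk**

Total step count: 27 (two reagent steps, eleven steps in each enantiomeric series, one further step in each series before union, three steps on the dimer). Longest linear sequence: 14 steps (1–6, 9–13, 25–27; the (R)-series line 14–24, 25–27 is equally long).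

The three steps most likely to fail:

1. Step 5 (step 18 is the same reaction on the enantiomer). The cyclised β-keto ester still carries an oxidisable enol, so it may be oxidised a second time at the anode (methoxylation or dimerisation at the carbon between the carbonyls). The enol ether may also be solvolysed before it couples. Fallback: block that carbon with chlorine and use a chemical one-electron oxidant. Setting out from 6, N-chlorosuccinimide with a trace of amine base in CH2Cl2 gives methyl (6S)-2-chloro-8,8-dimethoxy-3-oxo-6-(propan-2-yl)octanoate F1 (C2 epimers). The elimination conditions of step 4 convert it into methyl (6R,7E)-2-chloro-8-methoxy-3-oxo-6-(propan-2-yl)oct-7-enoate F2. Mn(OAc)3·2H2O with Cu(OAc)2 in methanol then effects the oxidative radical cyclisation to methyl (2S,3R)-1-chloro-2-(dimethoxymethyl)-6-oxo-3-(propan-2-yl)cyclohexane-1-carboxylate F3, which has no hydrogen between the carbonyls and cannot be oxidised again. Zn and NH4Cl in MeOH/THF remove the chlorine through the zinc enolate, whose protonation and equilibration place the ester equatorial. The sequence comes back to the route at 9.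

2. Step 12 (step 23 on the enantiomer). The hydrogen at C9a lies between two carbonyls, so the β-keto lactone may be converted into a zinc or titanium enolate faster than the carbenoid adds to C9, or C9a may epimerise through the enol. Fallback: a two-stage Peterson olefination with a weakly basic organocerium reagent. Setting out from 19, (trimethylsilyl)methylmagnesium chloride premixed with anhydrous CeCl3 in THF at −78 °C adds to the ketone only. This gives 2-(trimethylsilyl)ethyl (5aS,6R,9aS)-9-hydroxy-1-oxo-6-(propan-2-yl)-9-[(trimethylsilyl)methyl]-1,3,5a,6,7,8,9,9a-octahydro-2-benzoxepine-4-carboxylate F4 (either C9 epimer serves). TsOH·H2O in CH2Cl2 then induces the acid-type Peterson elimination. The sequence comes back to the route at 20.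

3. Step 27 (step 24 is the same reaction at the monomer stage, where a minor epimer can still be removed). Osmylation of the exocyclic alkene on the full dimer may show insufficient face selectivity or may touch an enoate, and a C9 epimer of the polar diol acid would be hard to separate. Fallback: set C9 of the (S)-limonene half before the union and carry the diol protected.
   - Setting out from 20, OsO4/NMO, if necessary with the matched cinchona ligand of the Sharpless system for reagent control, gives 2-(trimethylsilyl)ethyl (5aS,6R,9S,9aS)-9-hydroxy-9-(hydroxymethyl)-1-oxo-6-(propan-2-yl)-1,3,5a,6,7,8,9,9a-octahydro-2-benzoxepine-4-carboxylate F5, purified here.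
   - 2,2-Dimethoxypropane with pyridinium p-toluenesulfonate gives its 9-O,9-CH2O-isopropylidene acetal (spiro-dioxolane) F6.
   - TASF gives the acetonide acid F7.
   - EDC·HCl/DMAP with 36 gives the dimeric acetonide 2-(trimethylsilyl)ethyl ester F8.
   - TASF gives the dimeric acetonide acid F9.
   - 80% aqueous AcOH at rt removes the acetonide.

   The sequence comes back to the route at 39.

**Further compounds**

F1 | step 5 | methyl (6S)-2-chloro-8,8-dimethoxy-3-oxo-6-(propan-2-yl)octanoate (C2 epimers) | CC(C)[C@H](CC(OC)OC)CCC(=O)C(Cl)C(=O)OC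
F2 | step 5 | methyl (6R,7E)-2-chloro-8-methoxy-3-oxo-6-(propan-2-yl)oct-7-enoate (C2 epimers) | CC(C)[C@H](/C=C/OC)CCC(=O)C(Cl)C(=O)OC
F3 | step 5 | methyl (2S,3R)-1-chloro-2-(dimethoxymethyl)-6-oxo-3-(propan-2-yl)cyclohexane-1-carboxylate (C1 epimers) | CC(C)[C@H]1CCC(=O)C(Cl)(C(=O)OC)[C@@H]1C(OC)OC
F4 | step 12 | 2-(trimethylsilyl)ethyl (5aS,6R,9aS)-9-hydroxy-1-oxo-6-(propan-2-yl)-9-[(trimethylsilyl)methyl]-1,3,5a,6,7,8,9,9a-octahydro-2-benzoxepine-4-carboxylate (C9 epimers) | CC(C)[C@H]1CCC(O)(C[Si](C)(C)C)[C@H]2C(=O)OCC(C(=O)OCC[Si](C)(C)C)=C[C@H]12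
F5 | step 27 | 2-(trimethylsilyl)ethyl (5aS,6R,9S,9aS)-9-hydroxy-9-(hydroxymethyl)-1-oxo-6-(propan-2-yl)-1,3,5a,6,7,8,9,9a-octahydro-2-benzoxepine-4-carboxylate | CC(C)[C@H]1CC[C@@](O)(CO)[C@H]2C(=O)OCC(C(=O)OCC[Si](C)(C)C)=C[C@H]12
F6 | step 27 | isopropylidene acetal (spiro-dioxolane at C9) of F5 | CC(C)[C@H]1CC[C@@]3(COC(C)(C)O3)[C@H]2C(=O)OCC(C(=O)OCC[Si](C)(C)C)=C[C@H]12
F7 | step 27 | free carboxylic acid of F6 | CC(C)[C@H]1CC[C@@]3(COC(C)(C)O3)[C@H]2C(=O)OCC(C(=O)O)=C[C@H]12
F8 | step 27 | ester of F7 with the primary hydroxyl of 36 | CC(C)[C@H]1CC[C@@]5(COC(C)(C)O5)[C@H]2C(=O)OCC(C(=O)OC[C@@]3(O)CC[C@@H](C(C)C)[C@@H]4C=C(C(=O)OCC[Si](C)(C)C)COC(=O)[C@H]43)=C[C@H]12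
F9 | step 27 | free carboxylic acid of F8 | CC(C)[C@H]1CC[C@@]5(COC(C)(C)O5)[C@H]2C(=O)OCC(C(=O)OC[C@@]3(O)CC[C@@H](C(C)C)[C@@H]4C=C(C(=O)O)COC(=O)[C@H]43)=C[C@H]12
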